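The numbers in the tables were generated by integration with constants of no real substance, and the scatter is random.

**The leftover.** After 5.00 min the theta run has 50.0% of the starting complex charged in neither read complex, and the beta run has 35.0%, although incoming ligand was charged at 1.50 and 3.88 times the starting complex. The complex with one exchanged reads 31.0% and 31.0%, so we freeze it and follow the complex with two exchanged.

| flask | starting complex | incoming ligand | remark | time |
|---|---|---|---|---|
| theta | 0.16 M | 0.24 M | run made earlier |  |
| beta | 0.16 M | 0.62 M | run made earlier |  |
| summer | 0.16 M | 0.192 M |  | 5.0 min |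
| noon | 0.16 M | 0.320 M |  | 5.0 min |
| spring | 0.16 M | 0.400 M |  | 5.0 min |

| run | time / min | complex with two exchanged / % | complex with one exchanged / % |
|---|---|---|---|
| theta | 1.00 | 10.2 | 25.7 |
| theta | 2.00 | 14.9 | 27.4 |
| theta | 3.00 | 17.1 | 28.4 |
| theta | 4.00 | 18.2 | 29.7 |
| theta | 5.00 | 19.0 | 31.0 |
| beta | 0.417 | 13.7 | 28.0 |
| beta | 1.33 | 22.7 | 28.0 |
| beta | 2.50 | 29.1 | 28.8 |
| beta | 4.00 | 33.2 | 30.6 |
| beta | 5.00 | 34.0 | 31.0 |

(each reading ± 0.5 percentage points)



- final complex with two exchanged, as a percentage of the starting complex charged, for each flask in turn (summer, noon, spring)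

**Turned round.** Our measure is the ligand cost: incoming ligand charged per complex with two exchanged at the end, both as fractions of the starting complex charged. If the complex with two exchanged rose in proportion to the charge, the cost would be equal in both runs, and the beta run would read 49.1%. It reads 34.0%, so the cost climbs from 7.89 in the theta run to 11.4 in the beta run.

**Our line.** We take the cost as straight in the charge ratio, with its rise per unit of charge ratio at 1.47. Two runs cannot test that line. It gives 16.1%, 23.2% and 26.7% for summer, noon and spring.

**The forecast.** It expects 16%, 23% and 26.5%, having read from the runs that the complex with two exchanged “flattens well before the starting complex is used up”.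

**Result.** The flasks give 15.5%, 23.3% and 27.0%.

    starting complex + incoming ligand ⇌ leaving ligand + complex with one exchanged (K = 24.0, k = 0.0813 M⁻¹ s⁻¹)
    complex with one exchanged + incoming ligand ⇌ leaving ligand + complex with two exchanged (K = 12.0, k = 0.131 M⁻¹ s⁻¹)
    complex with two exchanged + incoming ligand ⇌ leaving ligand + complex with three exchanged (K = 2.40, k = 0.145 M⁻¹ s⁻¹)
    2 incoming ligand → self-condensation product (k = 0.0572 M⁻¹ s⁻¹)
    complex with one exchanged → over-reaction product (k = 3.65 × 10⁻⁶ s⁻¹)

**Spent ligand.** The line puts the noon cost at 8.63 and the spring cost at 9.37; those flasks stand at 8.58 and 9.26. In the summer flask the forward half-life of complex with one exchanged towards complex with two exchanged lengthens from 0.97 min at 0.424 min to 17 min at 5.00 min, longer than the 5.0 min run, with incoming ligand, the limiting reagent, down to 2.6% of its charge against 52% of starting complex.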